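## Analysis of the target

The target is catechin-(4α→8)-epigallocatechin 3-O-gallate. The upper flavan-3-ol has rings A (phloroglucinol type), C (pyran) and B (catechol). It is bonded through C4 to C8 of a lower flavan-3-ol with rings D, F and E (pyrogallol), whose O3 carries a galloyl ester (ring G). There are five stereocentres. Upper C2 (R), C3 (S) and C4 (S) are all-trans around ring C and correspond to (+)-catechin substituted on C4 trans to O3. Lower C2 (R) and C3 (R) are cis, with the ester on the axial oxygen. The two sets are joined only by the C4–C8 bond, so the lower pair gets little help from the upper triad and needs a reagent to set it. Sensitive points are the thirteen free phenols (two pyrogallol rings oxidise in air), the doubly benzylic, acid-labile C4–C8 bond, the base-labile gallate, and lower C2, which epimerises once C3 is a ketone. The difficulties are the 4→8 (not 4→6) constitution, the 4α configuration, and a cis-2,3 lower unit with a trioxygenated ring E, all under protection that can be removed in one neutral step. The strategy rests on ring F: the sequence ring D–O1–C2–ring E is, one oxidation level up, the ester of the ring D phenol with a 3,4,5-trioxygenated benzoic acid, and C3 is an aldehyde carbon on the C4 methylene. C2=C3 can therefore be made by reductive coupling of an aldehyde with an ester carbonyl, and ring E, C2 and the galloyl group all come from one gallic acid building block.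

## Retrosynthetic reasoning

**23 to 22.** The thirteen O–benzyl bonds are cut last. Benzyl ethers are the one protecting group that comes off under neutral, reductive conditions, which spare the ester, the C4–C8 bond and lower C2. So every phenol and upper O3 are benzylated from the start, and the forward step is a single hydrogenolysis.

**22 to 21 and 12.** The ester C–O bond on lower O3 is cut next. The gallate would not survive hydride or borane reagents, so it goes on after all redox steps on ring F. Acid chloride 12, made from acid 11, is used twice: once as this ester and once as the source of C2 and ring E.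

**21 to 20 to 19.** The cis alcohol 21 is traced to ketone 20 and that to the trans alcohol 19. A syn hydroboration can only give the trans alcohol, so C3 is corrected by oxidation followed by delivery of a bulky hydride to the face of the carbonyl away from ring E. This is the standard catechin-to-epicatechin inversion and leaves C2 alone.

**19 to 17.** The C2–H and C3–O bonds are removed to give the enol ether 17, a 2-aryl-4H-chromene. Both lower stereocentres then arise in one syn addition to a flat ring F, and a chiral borane chooses the face.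

**17 to 15.** This is the disconnection that defines the route. The C2=C3 bond is cut into the aldehyde carbon (C3) and the ester carbonyl carbon (C2) of 15. Cutting here turns ring E plus C2 into a simple acyl group on the ring D oxygen and turns C3–C4 into a two-carbon side chain on ring D. The forward reaction must couple the aldehyde with the ester carbonyl within one molecule and remove both carbonyl oxygens.

**15 to 13 to 10 and 12.** The aldehyde carbon comes from the internal carbon of an allyl group by oxidative cleavage of the alkene. The ester comes from phenol 10 and acid chloride 12. Acylation comes before cleavage, because a free ortho-hydroxy arylacetaldehyde would close to a lactol.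

**10 to 4 and 9.** The interflavan bond C4–C8 is cut into a flavan-4-yl cation equivalent 4 and the electron-rich phenol 9. This is the classical bond to form, and it lets the upper triad come from 1. Phenol 9 has the substitution pattern of ring A of a benzylated flavan (an oxygen flanked by a carbon substituent, two benzyloxy groups, and a free carbon next to the oxygen). Attack should therefore occur at the free carbon ortho to the hydroxyl, which becomes C8, and not at the carbon between the two benzyloxy groups. The forward step must also put the new bond trans to the C3 benzyloxy group.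

**9 to 7 to 5 and 6.** The C-allyl bond is traced to an O-allyl ether through a [3,3] shift. Doing this on the small symmetrical ether 7 gives one phenol only, and the 190 °C step is kept away from the flavan.

**4 to 3 to 2 to 1.** The C4–O bond of 4 comes from oxidation of the benzylic C4–H of 3 in the presence of an alcohol. The benzyl ethers of 3 come from (+)-catechin 1 in two alkylations, phenols first.

## Alternatives that were turned down

**Alternative 1:** The cut is in the upper unit, at C4–C4a and O1–C2 of ring C, so ring A is added last to a finished lower unit.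
- Forward key step: an (E)-enal on C8 of a benzylated, O3-silylated epigallocatechin (A2) is converted by a diarylprolinol silyl ether into its iminium ion. Phenol 5 adds through its ortho carbon to the β-carbon and closes through oxygen onto the aldehyde, giving lactol A1 with upper C4 set by the catalyst.
- For: C4 is set by a catalyst, the 4→8 link is fixed because the chain already sits on C8, and no flavanyl cation is involved.
- Against: the β-carbon of A2 carries a 2,6-dioxygenated, very electron-rich ring, which lowers the electrophilicity of the iminium ion and blocks approach of the phenol. The lower unit must first be made as a complete protected epigallocatechin and formylated at C8 rather than C6. A1 still lacks ring B on upper C2 and the oxygen on upper C3, which would have to be added 2,3-trans and 3,4-trans through the enol ether of the lactol, with two more stereocentres and several steps.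
- Comparison: this alternative is stronger on constitution, which is never in doubt, whereas the chosen route relies on a steric preference in step 6. The chosen route takes all three upper stereocentres from 1 in three steps, has only two stereocentres left to make, and confines its uncertainty to one step.

**Alternative 2:** All four bonds that tie upper ring C to its neighbours are cut at once: C4a–C4, C8a–O1, C3–C4 and O1–C2.
- Forward key step: fluoride releases a 3,5-dioxygenated aryne from silyl aryl triflate A6. The aryne adds across the C8 aldehyde of the perbenzylated lower unit A4, the benzoxete opens to an ortho-quinone methide, and this takes up (E)-enol carbonate A5 in a hetero-Diels–Alder reaction. The product is A3, the protected target with a benzyl carbonate on upper O3.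
- For: very high convergence (one ring, four bonds and three stereocentres in one step). The polarisation of a 3-alkoxyaryne puts oxygen on C8a as needed, (E) geometry should translate into 2,3-trans, and the carbonate leaves in the final hydrogenolysis.
- Against: nothing but the distant lower unit controls the absolute configuration of the three new centres, so diastereomer mixtures are expected. The endo/exo preference decides the 3,4 relationship. The cycloaddition must place the oxygen-bearing carbon on C4, which holds only if the aryl group outweighs the carbonate oxygen in polarising the alkene. A4 is a di-ortho-substituted, electron-rich aldehyde and a poor partner for the aryne, and fluoride threatens the aryl gallate.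
- Comparison: this alternative is stronger in convergence and step count. The chosen strategy offers stereochemical certainty instead: the upper triad comes with 1, and the lower pair is set by a chiral reagent on a rigid ring.

**Alternative 3:** The cut is in lower ring F at C3–C4 and O1–C2, a retro-hetero-Diels–Alder.
- Forward key step: a chiral phosphoric acid dehydrates the ortho-hydroxybenzyl alcohol A8 (ring D with the upper unit in place) to its ortho-quinone methide. This adds (Z)-enol gallate A9 to give A7, which is the same compound as 22.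
- For: ring F, both lower stereocentres and the gallate are formed in one step and only hydrogenolysis remains. (Z) geometry maps onto the cis relationship, and A8 is a close relative of 10.
- Against: the methide carbon is an unsubstituted CH2, so both new stereocentres lie on the dienophile, far from the acid bound at the quinone methide oxygen, and facial control is weak. Enol esters are poor partners for quinone methides. If the addition goes stepwise through a benzylic cation at C2, the cis geometry can leak to the more stable trans isomer. A Brønsted acid acting on an ionising substrate also endangers the C4–C8 bond on the very electron-rich ring D.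
- Comparison: this alternative is about five steps shorter after ring closure and clearly stronger in step economy. The chosen strategy uses those steps so that each stereochemical event rests on a well-understood reagent (syn hydroboration with a chiral borane, hindered hydride on a flavan-3-one), and it keeps acid away once the interflavan bond exists.

Key step: step 10

Assumptions:
- Ether 4 is taken to form as the 2,4-trans (4S) isomer. Its C4 configuration is lost on ionisation in step 6 and has no consequence.
- IpcBH2 is prepared beforehand from (+)-α-pinene and used as a THF solution. This enantiomer is chosen because it converts 1-arylcycloalkenes into (1S,2R)-trans-2-arylcycloalkanols, which corresponds in space to (2R,3S) in the chroman.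
- The titanium-bound intermediate 16 is drawn as its parent diol.

## Route

Step 1
Reactants: 1 (+)-catechin
Product: 2 5,7,3',4'-tetra-O-benzylcatechin
Conditions: BnBr, K2CO3, DMF, 0 °C to rt
Reagents that add atoms: benzyl bromide, BrCc1ccccc1
Why: Williamson ether synthesis; K2CO3 deprotonates only the four phenols, so the secondary alcohol stays free, and C2 and C3 are not touched at room temperature.

Step 2
Reactants: 2 5,7,3',4'-tetra-O-benzylcatechin
Product: 3 3,5,7,3',4'-penta-O-benzylcatechin
Conditions: NaH, BnBr, DMF, 0 °C to rt
Reagents that add atoms: benzyl bromide, BrCc1ccccc1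
Why: Williamson etherification of the remaining secondary alkoxide; with every phenol capped no quinone methide can form, so C2 cannot epimerise under the base.

Step 3
Reactants: 3 3,5,7,3',4'-penta-O-benzylcatechin
Product: 4 penta-O-benzyl-4-(2-ethoxyethoxy)catechin (2R,3S,4S)
Conditions: DDQ, 2-ethoxyethanol, CH2Cl2, rt
Reagents that add atoms: 2-ethoxyethanol, CCOCCO
Why: Benzylic oxidation by hydride abstraction; DDQ takes hydride from C4, the cation is stabilised by the ortho and para oxygens of ring A and is trapped by the alcohol on the face away from the C2 aryl group, and plain benzyl ethers resist DDQ.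

Step 4
Reactants: 5 3,5-bis(benzyloxy)phenol; 6 allyl bromide
Product: 7 1-(allyloxy)-3,5-bis(benzyloxy)benzene
Conditions: K2CO3, acetone, reflux
Reagents that add atoms: none
Why: Williamson O-allylation of the phenoxide; in acetone with K2CO3 alkylation on oxygen is expected to dominate over alkylation on carbon.

Step 5
Reactants: 7 1-(allyloxy)-3,5-bis(benzyloxy)benzene
Product: 9 2-allyl-3,5-bis(benzyloxy)phenol, via dienone 8 (not isolated)
Conditions: N,N-diethylaniline, 190 °C, argon
Reagents that add atoms: none
Why: Aromatic Claisen rearrangement, a [3,3]-sigmatropic shift to dienone 8 followed by tautomerisation; the two ortho carbons are equivalent, so a single phenol should form, and the para carbon is not reached while an ortho hydrogen is available.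

Step 6
Reactants: 4 penta-O-benzyl-4-(2-ethoxyethoxy)catechin (2R,3S,4S); 9 2-allyl-3,5-bis(benzyloxy)phenol
Product: 10 2-allyl-3,5-bis(benzyloxy)-6-(penta-O-benzylcatechin-4α-yl)phenol
Conditions: TMSOTf (0.2 equiv), 9 (3 equiv), CH2Cl2, −78 °C; aq. NaHCO3
Reagents that add atoms: none
Why: Friedel–Crafts alkylation by a flavan-4-yl cation, the standard interflavan coupling; TMSOTf ionises the C4 ether and the cation is attacked by the free carbon of 9 ortho to the hydroxyl, which is less hindered than the carbon between the two benzyloxy groups, as C8 is preferred over C6 in a benzylated flavan. The arene approaches anti to the C3 benzyloxy group, which sets C4 as 4α (3,4-trans), and the isolated alkene is far less nucleophilic than the ring at −78 °C.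

Step 7
Reactants: 11 3,4,5-tris(benzyloxy)benzoic acid
Product: 12 3,4,5-tris(benzyloxy)benzoyl chloride
Conditions: (COCl)2, DMF (cat.), CH2Cl2, 0 °C to rt; evaporation
Reagents that add atoms: oxalyl chloride, O=C(Cl)C(Cl)=O
Why: Acid chloride formation through the Vilsmeier-type chloroiminium ion; aryl benzyl ethers are inert and the crude chloride serves steps 8 and 14.

Step 8
Reactants: 10 2-allyl-3,5-bis(benzyloxy)-6-(penta-O-benzylcatechin-4α-yl)phenol; 12 3,4,5-tris(benzyloxy)benzoyl chloride
Product: 13 3,4,5-tris(benzyloxy)benzoate of phenol 10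
Conditions: NaH, THF, 0 °C; then 12, 0 °C to rt
Reagents that add atoms: none
Why: O-acylation of a sodium phenoxide with an acid chloride; irreversible deprotonation overcomes the hindrance of the two ortho substituents, and the molecule has no other acidic site.

Step 9
Reactants: 13 3,4,5-tris(benzyloxy)benzoate of phenol 10
Product: 15 aryl ester aldehyde in which the allyl group of 13 has become CH2CHO, via diol 14 (not isolated)
Conditions: OsO4 (cat.), NaIO4, 2,6-lutidine, dioxane/H2O, rt; used at once
Reagents that add atoms: OsO4, O=[Os](=O)(=O)=O; NaIO4, [Na+].[O-]I(=O)(=O)=O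
Why: Lemieux–Johnson oxidation; OsO4 dihydroxylates the only alkene to diol 14 and periodate cleaves the diol and restores OsO4, while 2,6-lutidine limits over-oxidation. The ester on the ring D oxygen prevents lactol formation, and the arylacetaldehyde is taken on without storage.

Step 10
Reactants: 15 aryl ester aldehyde in which the allyl group of 13 has become CH2CHO
Product: 17 5,7-bis(benzyloxy)-2-[3,4,5-tris(benzyloxy)phenyl]-8-(penta-O-benzylcatechin-4α-yl)-4H-chromene, via titanium diolate 16 (not isolated)
Conditions: TiCl3, Zn dust, DME, reflux; 15 in DME added over 12 h by syringe pump; filtration through basic alumina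
Reagents that add atoms: none
Why: Low-valent titanium made from TiCl3 and zinc dust transfers an electron to the aldehyde, the more easily reduced carbonyl, and the titanium-bound ketyl carbon (C3) adds to the carbonyl carbon of the neighbouring aryl ester (C2). The titanium diolate 16 is then deoxygenated on the titanium surface, as in the second stage of a McMurry reaction, which leaves C2=C3 as an enol ether. The closest known reactions are the titanium-induced oxo-ester cyclisations that turn ortho-acyloxyaryl ketones into benzofurans and keto esters into cyclic enol ethers; here the tether is one methylene longer and the carbonyl partner is an aldehyde. Ring F closes in a 6-exo-trig mode, the attacked C=O lying outside the forming ring, and the double bond ends inside the ring because the two titanium-bound oxygens are removed while the aryl oxygen O1 stays. No stereocentre is formed, and the three of the upper unit are remote and carry no hydrogen that is acidic under these conditions. The selectivity needed is intramolecular aldehyde–ester coupling against pinacol coupling of two aldehydes; the ortho arrangement of the two groups makes the six-membered closure entropically cheap, and slow addition at high dilution supports it. Only benzyl ethers and C–C bonds are present besides the two carbonyls, and the product is kept away from acid so that the enol ether is not hydrolysed.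

Step 11
Reactants: 17 5,7-bis(benzyloxy)-2-[3,4,5-tris(benzyloxy)phenyl]-8-(penta-O-benzylcatechin-4α-yl)-4H-chromene
Product: 19 deca-O-benzyl catechin-(4α→8)-gallocatechin (lower unit 2R,3S; free lower 3-OH), via alkylborane 18 (not isolated)
Conditions: IpcBH2 [from (+)-α-pinene], THF, −25 to 0 °C; then NaOH aq., H2O2, 0 °C to rt
Reagents that add atoms: hydrogen peroxide, OO; monoisopinocampheylborane, C[C@H]1[C@H](B)C[C@@H]2C[C@H]1C2(C)C (its boron and terpene group are present in 18 only)
Why: Asymmetric hydroboration–oxidation of a trisubstituted enol ether; boron goes to C3, the carbon β to O1 and to ring E, and hydrogen to C2 on the same face, so oxidation with retention gives the 2,3-trans alcohol. The face is chosen by the reagent, whose (+)-α-pinene-derived enantiomer is the one that turns 1-arylcycloalkenes into (1S,2R)-trans-2-arylcycloalkanols, the spatial counterpart of lower (2R,3S); the remote upper unit on C8 should add little bias.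

Step 12
Reactants: 19 deca-O-benzyl catechin-(4α→8)-gallocatechin (lower unit 2R,3S; free lower 3-OH)
Product: 20 lower-unit flavan-3-one (2R) of the deca-O-benzyl dimer
Conditions: Dess–Martin periodinane, CH2Cl2 (water-saturated), rt
Reagents that add atoms: none
Why: Dess–Martin oxidation of the secondary alcohol under near-neutral conditions, with no acid strong enough to ionise the C4–C8 bond and no base to epimerise C2 of the ketone; the ketone is used directly.

Step 13
Reactants: 20 lower-unit flavan-3-one (2R) of the deca-O-benzyl dimer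
Product: 21 deca-O-benzyl catechin-(4α→8)-epigallocatechin (lower unit 2R,3R; free lower 3-OH)
Conditions: L-selectride Li[HB(sec-Bu)3], LiBr, THF, −78 °C; then H2O
Reagents that add atoms: none
Why: Diastereoselective ketone reduction with a bulky trialkylborohydride, the known catechin-to-epicatechin inversion; hydride attacks C3 from the equatorial side, away from ring E, and gives the axial (3R) alcohol cis to the C2 aryl group, while −78 °C keeps the enolisable C2 from epimerising.

Step 14
Reactants: 21 deca-O-benzyl catechin-(4α→8)-epigallocatechin (lower unit 2R,3R; free lower 3-OH); 12 3,4,5-tris(benzyloxy)benzoyl chloride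
Product: 22 trideca-O-benzyl catechin-(4α→8)-epigallocatechin 3-O-gallate
Conditions: Et3N, DMAP (cat.), CH2Cl2, rt
Reagents that add atoms: none
Why: DMAP-catalysed acylation through the acylpyridinium ion; the only free hydroxyl is the axial lower 3-OH, and its configuration is kept because the C3–O bond is not broken.

Step 15
Reactants: 22 trideca-O-benzyl catechin-(4α→8)-epigallocatechin 3-O-gallate
Product: 23 catechin-(4α→8)-epigallocatechin 3-O-gallate (CNP0246304.1)
Conditions: H2 (1 atm), Pd(OH)2/C, THF/MeOH/H2O, rt; filtration under argon, lyophilisation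
Reagents that add atoms: none
Why: Hydrogenolysis of all thirteen benzyl ethers (twelve aryl, one alkyl) over Pd(OH)2/C under neutral conditions; the ester, the interflavan bond and the five stereocentres are not affected, and exclusion of air protects the pyrogallol rings.

## Compound list

1 | (+)-catechin, (2R,3S)-2-(3,4-dihydroxyphenyl)chromane-3,5,7-triol | O[C@H]1Cc2c(O)cc(O)cc2O[C@@H]1c1ccc(O)c(O)c1 | starting material
2 | 5,7,3',4'-tetra-O-benzylcatechin (2R,3S) | O[C@H]1Cc2c(OCc9ccccc9)cc(OCc9ccccc9)cc2O[C@@H]1c1ccc(OCc9ccccc9)c(OCc9ccccc9)c1 | intermediate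
3 | 3,5,7,3',4'-penta-O-benzylcatechin (2R,3S) | O(Cc9ccccc9)[C@H]1Cc2c(OCc9ccccc9)cc(OCc9ccccc9)cc2O[C@@H]1c1ccc(OCc9ccccc9)c(OCc9ccccc9)c1 | intermediate
4 | (2R,3S,4S)-penta-O-benzyl-4-(2-ethoxyethoxy)catechin, the 2,4-trans C4 ether | CCOCCO[C@H]1c2c(OCc9ccccc9)cc(OCc9ccccc9)cc2O[C@H](c2ccc(OCc9ccccc9)c(OCc9ccccc9)c2)[C@H]1OCc9ccccc9 | intermediate
5 | 3,5-bis(benzyloxy)phenol | Oc1cc(OCc2ccccc2)cc(OCc2ccccc2)c1 | starting material
6 | allyl bromide | C=CCBr | starting material
7 | 1-(allyloxy)-3,5-bis(benzyloxy)benzene | C=CCOc1cc(OCc9ccccc9)cc(OCc9ccccc9)c1 | intermediate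
8 | 6-allyl-3,5-bis(benzyloxy)cyclohexa-2,4-dien-1-one (racemic, not isolated) | C=CCC1C(=O)C=C(OCc9ccccc9)C=C1OCc9ccccc9 | intermediate
9 | 2-allyl-3,5-bis(benzyloxy)phenol | C=CCc1c(O)cc(OCc9ccccc9)cc1OCc9ccccc9 | intermediate
10 | 2-allyl-3,5-bis(benzyloxy)-6-(penta-O-benzylcatechin-4α-yl)phenol; upper unit 2R,3S with the aryl group on C4 trans to O3 | C=CCc1c(OCc9ccccc9)cc(OCc9ccccc9)c([C@@H]3c4c(OCc9ccccc9)cc(OCc9ccccc9)cc4O[C@H](c4ccc(OCc9ccccc9)c(OCc9ccccc9)c4)[C@H]3OCc9ccccc9)c1O | intermediate
11 | 3,4,5-tris(benzyloxy)benzoic acid | O=C(O)c1cc(OCc2ccccc2)c(OCc2ccccc2)c(OCc2ccccc2)c1 | starting material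
12 | 3,4,5-tris(benzyloxy)benzoyl chloride | O=C(Cl)c1cc(OCc9ccccc9)c(OCc9ccccc9)c(OCc9ccccc9)c1 | intermediate
13 | 2-allyl-3,5-bis(benzyloxy)-6-(penta-O-benzylcatechin-4α-yl)phenyl 3,4,5-tris(benzyloxy)benzoate | C=CCc1c(OCc9ccccc9)cc(OCc9ccccc9)c([C@@H]3c4c(OCc9ccccc9)cc(OCc9ccccc9)cc4O[C@H](c4ccc(OCc9ccccc9)c(OCc9ccccc9)c4)[C@H]3OCc9ccccc9)c1OC(=O)c1cc(OCc9ccccc9)c(OCc9ccccc9)c(OCc9ccccc9)c1 | intermediate
14 | 2,3-dihydroxypropyl analogue of 13 (both epimers at the secondary carbinol, not isolated) | OCC(O)Cc1c(OCc9ccccc9)cc(OCc9ccccc9)c([C@@H]3c4c(OCc9ccccc9)cc(OCc9ccccc9)cc4O[C@H](c4ccc(OCc9ccccc9)c(OCc9ccccc9)c4)[C@H]3OCc9ccccc9)c1OC(=O)c1cc(OCc9ccccc9)c(OCc9ccccc9)c(OCc9ccccc9)c1 | intermediate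
15 | 3,5-bis(benzyloxy)-2-(2-oxoethyl)-6-(penta-O-benzylcatechin-4α-yl)phenyl 3,4,5-tris(benzyloxy)benzoate | O=CCc1c(OCc9ccccc9)cc(OCc9ccccc9)c([C@@H]3c4c(OCc9ccccc9)cc(OCc9ccccc9)cc4O[C@H](c4ccc(OCc9ccccc9)c(OCc9ccccc9)c4)[C@H]3OCc9ccccc9)c1OC(=O)c1cc(OCc9ccccc9)c(OCc9ccccc9)c(OCc9ccccc9)c1 | intermediate
16 | titanium 2,3-diolate of ring F, drawn as the parent 5,7-bis(benzyloxy)-2-[3,4,5-tris(benzyloxy)phenyl]-8-(penta-O-benzylcatechin-4α-yl)chromane-2,3-diol (C2 and C3 unassigned, not isolated) | OC1Cc2c(OCc9ccccc9)cc(OCc9ccccc9)c([C@@H]3c4c(OCc9ccccc9)cc(OCc9ccccc9)cc4O[C@H](c4ccc(OCc9ccccc9)c(OCc9ccccc9)c4)[C@H]3OCc9ccccc9)c2OC1(O)c1cc(OCc9ccccc9)c(OCc9ccccc9)c(OCc9ccccc9)c1 | intermediate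
17 | 5,7-bis(benzyloxy)-2-[3,4,5-tris(benzyloxy)phenyl]-8-(penta-O-benzylcatechin-4α-yl)-4H-chromene | C1(c5cc(OCc9ccccc9)c(OCc9ccccc9)c(OCc9ccccc9)c5)=CCc2c(OCc9ccccc9)cc(OCc9ccccc9)c([C@@H]3c4c(OCc9ccccc9)cc(OCc9ccccc9)cc4O[C@H](c4ccc(OCc9ccccc9)c(OCc9ccccc9)c4)[C@H]3OCc9ccccc9)c2O1 | intermediate
18 | (isopinocampheyl)borane carrying the lower chroman on boron through C3 (lower unit 2S, boron trans to ring E; not isolated) | B([C@@H]5C[C@@H]6C[C@H]([C@H]5C)C6(C)C)[C@H]1Cc2c(OCc9ccccc9)cc(OCc9ccccc9)c([C@@H]3c4c(OCc9ccccc9)cc(OCc9ccccc9)cc4O[C@H](c4ccc(OCc9ccccc9)c(OCc9ccccc9)c4)[C@H]3OCc9ccccc9)c2O[C@@H]1c1cc(OCc9ccccc9)c(OCc9ccccc9)c(OCc9ccccc9)c1 | intermediate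
19 | deca-O-benzyl catechin-(4α→8)-gallocatechin, lower unit (2R,3S) with free 3-OH | O[C@H]1Cc2c(OCc9ccccc9)cc(OCc9ccccc9)c([C@@H]3c4c(OCc9ccccc9)cc(OCc9ccccc9)cc4O[C@H](c4ccc(OCc9ccccc9)c(OCc9ccccc9)c4)[C@H]3OCc9ccccc9)c2O[C@@H]1c1cc(OCc9ccccc9)c(OCc9ccccc9)c(OCc9ccccc9)c1 | intermediate
20 | lower-unit 3-ketone of the deca-O-benzyl dimer, (2R) | O=C1Cc2c(OCc9ccccc9)cc(OCc9ccccc9)c([C@@H]3c4c(OCc9ccccc9)cc(OCc9ccccc9)cc4O[C@H](c4ccc(OCc9ccccc9)c(OCc9ccccc9)c4)[C@H]3OCc9ccccc9)c2O[C@@H]1c1cc(OCc9ccccc9)c(OCc9ccccc9)c(OCc9ccccc9)c1 | intermediate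
21 | deca-O-benzyl catechin-(4α→8)-epigallocatechin, lower unit (2R,3R) with free 3-OH | O[C@@H]1Cc2c(OCc9ccccc9)cc(OCc9ccccc9)c([C@@H]3c4c(OCc9ccccc9)cc(OCc9ccccc9)cc4O[C@H](c4ccc(OCc9ccccc9)c(OCc9ccccc9)c4)[C@H]3OCc9ccccc9)c2O[C@@H]1c1cc(OCc9ccccc9)c(OCc9ccccc9)c(OCc9ccccc9)c1 | intermediate
22 | trideca-O-benzyl catechin-(4α→8)-epigallocatechin 3-O-gallate | O=C(O[C@@H]1Cc2c(OCc9ccccc9)cc(OCc9ccccc9)c([C@@H]3c4c(OCc9ccccc9)cc(OCc9ccccc9)cc4O[C@H](c4ccc(OCc9ccccc9)c(OCc9ccccc9)c4)[C@H]3OCc9ccccc9)c2O[C@@H]1c1cc(OCc9ccccc9)c(OCc9ccccc9)c(OCc9ccccc9)c1)c1cc(OCc9ccccc9)c(OCc9ccccc9)c(OCc9ccccc9)c1 | intermediate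
23 | catechin-(4α→8)-epigallocatechin 3-O-gallate, upper unit (2R,3S,4S), lower unit (2R,3R) | O=C(O[C@@H]1Cc2c(O)cc(O)c([C@@H]3c4c(O)cc(O)cc4O[C@H](c4ccc(O)c(O)c4)[C@H]3O)c2O[C@@H]1c1cc(O)c(O)c(O)c1)c1cc(O)c(O)c(O)c1 | target

## Step count and risks

Total: 15 steps. Longest linear sequence: 12 steps (1, 2, 3, 6, 8, 9, 10, 11, 12, 13, 14, 15). Steps 4 and 5 and step 7 are side branches.

**Step 10 (key step).**
- What may go wrong: pinacol coupling between two aldehyde molecules, or plain reduction of the aldehyde, may outrun attack on the hindered, electron-rich aryl ester. The tetrahedral adduct may open by loss of the ring D phenoxide (acyl transfer to carbon) and end as a hydroxy ketone or ketone instead of the enol ether. Titanium and zinc chlorides at reflux may take off benzyl groups or ionise the C4–C8 bond. The enol ether may hydrolyse on an acidic work-up. Partial debenzylation alone could be repaired by re-benzylation, since all protecting groups are the same.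
- Fallback: it sets out from 13 and returns at 17. The ester carbonyl of 13 is methylenated with Cp2TiMe2 (toluene, 70 °C) to the aryl 1-arylvinyl ether F1. Ring-closing metathesis between this enol ether and the allyl group, with second-generation Grubbs catalyst RuCl2(=CHPh)(PCy3)(H2IMes) in toluene at 70 °C, closes ring F with loss of ethylene and gives 17. The same C2=C3 bond is then made by olefination and metathesis instead of reductive coupling, and step 9 is not needed.

**Step 11.**
- What may go wrong: poor facial selectivity if the chiral reagent and the bulky upper unit on C8 oppose each other; slow addition to a trisubstituted enol ether flanked by ring E; and β-elimination of the β-alkoxyborane, which would open ring F.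
- Fallback: it sets out from 17 and returns at 21. Compound 17 is hydroborated with BH3·SMe2 and oxidised (NaOH, H2O2), giving the 2,3-trans alcohols as a pair, 19 and its lower-unit (2S,3R) diastereomer F2. The mixture is oxidised with Dess–Martin periodinane to ketone 20 and its C2 epimer F3. These interconvert through the enol under the basic conditions of an asymmetric transfer hydrogenation (RuCl(p-cymene)[(R,R)-TsDPEN] or its enantiomer, HCO2H/Et3N). Dynamic kinetic resolution should funnel both into the cis alcohol 21, the catalyst enantiomer being chosen on a model 2-arylchroman-3-one for the (2R,3R) sense. Stereocontrol thus moves from the alkene addition to the ketone reduction.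

**Step 6.**
- What may go wrong: attack at the ring carbon between the two benzyloxy groups (wrong constitution); alkylation on the phenol oxygen; a second alkylation of the product; some 3,4-cis isomer; or acid-induced closure of the ortho-allylphenol to a dihydrobenzofuran if the mixture warms before the quench.
- Fallback: it sets out from 4 and 5 and returns at 10. Ether 4 is coupled (TMSOTf, CH2Cl2, −78 °C) with an excess of the unsubstituted phenol 5, which offers two equivalent carbons ortho to the hydroxyl and carries no alkene, to give the 2-(penta-O-benzylcatechin-4α-yl)-3,5-bis(benzyloxy)phenol F4. O-Allylation with 6 (K2CO3, acetone) gives allyl ether F5. Claisen rearrangement (N,N-diethylaniline, 190 °C) through dienone F6, which is not isolated, can deliver the allyl group only to the single free ortho carbon and gives 10.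

## Further compounds

F1 | step 10 | 2-allyl-3,5-bis(benzyloxy)-6-(penta-O-benzylcatechin-4α-yl)phenyl 1-[3,4,5-tris(benzyloxy)phenyl]vinyl ether | C=CCc1c(OCc9ccccc9)cc(OCc9ccccc9)c([C@@H]3c4c(OCc9ccccc9)cc(OCc9ccccc9)cc4O[C@H](c4ccc(OCc9ccccc9)c(OCc9ccccc9)c4)[C@H]3OCc9ccccc9)c1OC(=C)c1cc(OCc9ccccc9)c(OCc9ccccc9)c(OCc9ccccc9)c1
F2 | step 11 | deca-O-benzyl dimer with the lower unit (2S,3R)-trans and free 3-OH, the lower-unit diastereomer of 19 | O[C@@H]1Cc2c(OCc9ccccc9)cc(OCc9ccccc9)c([C@@H]3c4c(OCc9ccccc9)cc(OCc9ccccc9)cc4O[C@H](c4ccc(OCc9ccccc9)c(OCc9ccccc9)c4)[C@H]3OCc9ccccc9)c2O[C@H]1c1cc(OCc9ccccc9)c(OCc9ccccc9)c(OCc9ccccc9)c1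
F3 | step 11 | lower-unit 3-ketone with (2S) configuration, the C2 epimer of 20 | O=C1Cc2c(OCc9ccccc9)cc(OCc9ccccc9)c([C@@H]3c4c(OCc9ccccc9)cc(OCc9ccccc9)cc4O[C@H](c4ccc(OCc9ccccc9)c(OCc9ccccc9)c4)[C@H]3OCc9ccccc9)c2O[C@H]1c1cc(OCc9ccccc9)c(OCc9ccccc9)c(OCc9ccccc9)c1
F4 | step 6 | 3,5-bis(benzyloxy)-2-(penta-O-benzylcatechin-4α-yl)phenol | Oc1cc(OCc9ccccc9)cc(OCc9ccccc9)c1[C@@H]3c4c(OCc9ccccc9)cc(OCc9ccccc9)cc4O[C@H](c4ccc(OCc9ccccc9)c(OCc9ccccc9)c4)[C@H]3OCc9ccccc9
F5 | step 6 | allyl ether of F4, 1-(allyloxy)-3,5-bis(benzyloxy)-2-(penta-O-benzylcatechin-4α-yl)benzene | C=CCOc1cc(OCc9ccccc9)cc(OCc9ccccc9)c1[C@@H]3c4c(OCc9ccccc9)cc(OCc9ccccc9)cc4O[C@H](c4ccc(OCc9ccccc9)c(OCc9ccccc9)c4)[C@H]3OCc9ccccc9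
F6 | step 6 | 6-allyl-3,5-bis(benzyloxy)-2-(penta-O-benzylcatechin-4α-yl)cyclohexa-2,4-dien-1-one (both epimers at the allyl-bearing carbon, not isolated) | C=CCC1C(=O)C([C@@H]3c4c(OCc9ccccc9)cc(OCc9ccccc9)cc4O[C@H](c4ccc(OCc9ccccc9)c(OCc9ccccc9)c4)[C@H]3OCc9ccccc9)=C(OCc9ccccc9)C=C1OCc9ccccc9
A1 | alternative 1 | (4S)-4-aryl-5,7-bis(benzyloxy)chroman-2-ol on C8 of the O3-silylated, benzylated epigallocatechin, anomeric mixture at C2 | CC(C)(C)[Si](C)(C)O[C@@H]1Cc2c(OCc9ccccc9)cc(OCc9ccccc9)c([C@@H]3c4c(OCc9ccccc9)cc(OCc9ccccc9)cc4OC(O)C3)c2O[C@@H]1c1cc(OCc9ccccc9)c(OCc9ccccc9)c(OCc9ccccc9)c1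
A2 | alternative 1 | (E)-3-aryl-propenal in which the aryl group is C8 of 3-O-TBS-penta-O-benzyl-epigallocatechin | CC(C)(C)[Si](C)(C)O[C@@H]1Cc2c(OCc9ccccc9)cc(OCc9ccccc9)c(/C=C/C=O)c2O[C@@H]1c1cc(OCc9ccccc9)c(OCc9ccccc9)c(OCc9ccccc9)c1
A3 | alternative 2 | perbenzylated target carrying a benzyl carbonate on upper O3 | O=C(O[C@@H]1Cc2c(OCc9ccccc9)cc(OCc9ccccc9)c([C@@H]3c4c(OCc9ccccc9)cc(OCc9ccccc9)cc4O[C@H](c4ccc(OCc9ccccc9)c(OCc9ccccc9)c4)[C@H]3OC(=O)OCc9ccccc9)c2O[C@@H]1c1cc(OCc9ccccc9)c(OCc9ccccc9)c(OCc9ccccc9)c1)c1cc(OCc9ccccc9)c(OCc9ccccc9)c(OCc9ccccc9)c1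
A4 | alternative 2 | octa-O-benzyl epigallocatechin 3-O-gallate 8-carbaldehyde | O=C(O[C@@H]1Cc2c(OCc9ccccc9)cc(OCc9ccccc9)c(C=O)c2O[C@@H]1c1cc(OCc9ccccc9)c(OCc9ccccc9)c(OCc9ccccc9)c1)c1cc(OCc9ccccc9)c(OCc9ccccc9)c(OCc9ccccc9)c1
A5 | alternative 2 | benzyl (E)-2-[3,4-bis(benzyloxy)phenyl]vinyl carbonate | O=C(OCc9ccccc9)O/C=C/c1ccc(OCc9ccccc9)c(OCc9ccccc9)c1
A6 | alternative 2 | 3,5-bis(benzyloxy)-2-(trimethylsilyl)phenyl trifluoromethanesulfonate | C[Si](C)(C)c1c(OCc9ccccc9)cc(OCc9ccccc9)cc1OS(=O)(=O)C(F)(F)F
A7 | alternative 3 | fully benzylated target, identical with 22 | O=C(O[C@@H]1Cc2c(OCc9ccccc9)cc(OCc9ccccc9)c([C@@H]3c4c(OCc9ccccc9)cc(OCc9ccccc9)cc4O[C@H](c4ccc(OCc9ccccc9)c(OCc9ccccc9)c4)[C@H]3OCc9ccccc9)c2O[C@@H]1c1cc(OCc9ccccc9)c(OCc9ccccc9)c(OCc9ccccc9)c1)c1cc(OCc9ccccc9)c(OCc9ccccc9)c(OCc9ccccc9)c1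
A8 | alternative 3 | 3,5-bis(benzyloxy)-2-(hydroxymethyl)-6-(penta-O-benzylcatechin-4α-yl)phenol | OCc1c(OCc9ccccc9)cc(OCc9ccccc9)c([C@@H]3c4c(OCc9ccccc9)cc(OCc9ccccc9)cc4O[C@H](c4ccc(OCc9ccccc9)c(OCc9ccccc9)c4)[C@H]3OCc9ccccc9)c1O
A9 | alternative 3 | (Z)-2-[3,4,5-tris(benzyloxy)phenyl]vinyl 3,4,5-tris(benzyloxy)benzoate | O=C(O/C=C\c1cc(OCc9ccccc9)c(OCc9ccccc9)c(OCc9ccccc9)c1)c1cc(OCc9ccccc9)c(OCc9ccccc9)c(OCc9ccccc9)c1
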